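The earlier runs and the new flask were computed with made-up constants, noise included.

| flask | substrate | temperature | remark | time |
|---|---|---|---|---|
| delta | 0.069 M | 20 °C | the very flask that is asked about, followed so far |  |
| epsilon | 0.069 M | 26 °C | run made earlier |  |
| flask | 0.069 M | 20 °C |  | 8.0 d |

| delta: time / d | delta: target / % | epsilon: time / d | epsilon: target / % |
|---|---|---|---|
| 0.500 | 35.6 | 0.500 | 31.3 |
| 0.833 | 29.8 | 0.833 | 31.9 |
| 1.25 | 24.9 | 1.25 | 29.0 |
| 2.50 | 22.1 | 2.50 | 29.0 |
| 4.00 | 20.1 | 4.00 | 30.5 |
| 6.00 | 19.7 | 6.00 | 29.9 |

(readings scatter by 1 percentage point)

- amber: at 8.0 d raise the temperature by 25 K, then wait 8.0 d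
- violet: at 8.0 d take out 90% of the target then present, then wait 8.0 d
- teal: at 8.0 d add substrate, 50.0% of the amount charged, then wait 8.0 d
- red: change nothing and wait 8.0 d more

- target that was removed still counts
- additions bring no volume worth counting

- target, in percent of the substrate first charged, at 8.0 d
- the option that brings most further target ("none" if no option brings more than 2 percentage points) (amber / violet / teal / red / none)
- target present, with what was taken out counted in, in percent of the substrate first charged, after violet
- target present, with what was taken out counted in, in percent of the substrate first charged, after red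

- At early times the delta flask reads 35.6% at 0.500 d and falls. From 4.00 d on it stands still: its last two readings differ by 0.4 percentage points, less than the scatter of 1 point.
- I read this as kinetic control giving way to thermodynamic control, and I call the mean of those two readings the plateau share s, meaning c(target) over the charged c(substrate): 19.9%. So I commit to s for now and for red. Red would pay if the target were still climbing by 2 points, but it is not climbing.
- Now I turn the question round: what would make amber lose? Violet takes out 90% of the target, so a share 17.9% of the charge leaves the flask. If what stays in the flask returns to share s of itself, the total with the removed target counted in becomes 34.2%. This is my break-even share: an amber flask whose target ends below it loses to violet.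
- If the added substrate also ends at share s, teal brings 10 points, less than violet's 14 points.
- The epsilon run, at 26 °C, stands near 29.8%. That warming already covers 69.2% of the way from s to the break-even share, and amber offers 25 K. So I choose amber, and I commit to 34.2% for violet.
- The forecast, reading “a true equilibrium between target and a sink”, gives 19.6% for now, 34% for violet, 19.6% for red and amber as the choice, against my 19.9% and 34.2%.
- The flask gives 20.0% at 8.0 d, 34.3% after violet and 19.9% after red. Amber leads with 33 points, against 14 points for violet and 9.9 points for teal.

    substrate ⇌ target (K = 1.30, k = 4.90 × 10⁻⁴ s⁻¹, Ea = 78.0 kJ mol⁻¹, ΔH = 12.0 kJ mol⁻¹)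
    2 substrate → self-condensation product (k = 5.50 × 10⁻⁷ M⁻¹ s⁻¹, Ea = 90.0 kJ mol⁻¹)
    substrate ⇌ isomer of the product (K = 4.20, k = 1.50 × 10⁻⁵ s⁻¹, Ea = 96.0 kJ mol⁻¹, ΔH = −72.0 kJ mol⁻¹)
    target ⇌ isomer of the product (k = 1.00 × 10⁻⁵ s⁻¹, Ea = 91.0 kJ mol⁻¹)
    (constants at 20 °C)

- Put through with the flask's 20.0%, the break-even share becomes 34.4%, beside violet's 34.3%. The share lumps the rest into one pool, yet at 8.00 d the flask holds 15.4% substrate, 64.5% isomer of the product and 0.179% self-condensation product. The relaxation half-life of target and isomer of the product, by that step alone and both ways together, is 0.613 d, short against 8.0 d. The neighbouring flask, the same charge run at 45 °C from the start, goes through the same reckoning: at 8.00 d its target stands at 53.0%, above the break-even share of 34.2%, with isomer of the product at 11.4%.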